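(All runs are calculated with constants of no real substance; noise was put on by code.)

At early times the substrate falls further than the target rises: the violet run has lost 5.40% of its substrate at 1.00 min and shows 0.5% target. So I suppose a second route beside the catalysed one, and I want the odds between them.

| setting | violet | teal | amber | flask |
|---|---|---|---|---|
| substrate | 35 mM | 35 mM | 70 mM | 35 mM |
| gas phase | 2.6 mM (held) | 2.6 mM (held) | 2.6 mM (held) | 2.6 mM (held) |
| free catalyst | 4.9 mM | 4.9 mM | 4.9 mM | 4.9 mM |
| impurity | 1.7 mM | 2.6 mM | 1.2 mM | 1.2 mM |
| remark | run made earlier | run made earlier | run made earlier |  |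
| time |  |  |  | 10 min |

- violet (time / min: target / %, substrate / %): 1.00: 0.5, 94.6; 3.00: 2.1, 82.9; 5.00: 4.5, 72.8; 8.00: 5.8, 58.0
- teal (time / min: target / %, substrate / %): 0.667: 0.5, 96.4; 1.33: 1.6, 92.9; 3.00: 2.0, 83.7; 8.00: 5.3, 60.7
- amber (time / min: target / %, substrate / %): 2.00: 1.5, 89.8; 4.00: 4.0, 78.4; 6.00: 5.7, 69.2; 8.00: 7.0, 61.7

(scatter of a reading: 0.5 percentage points)

* the target standing at 10 min, as a percentage of the substrate charged
* the change that raises the amount of target at 10 min, in percent of the substrate charged most ("none" if none brings more than 2 percentage points) (Sunday's / Tuesday's / Saturday's / none)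
* amount of target at 10 min, in percent of the substrate charged, after Saturday's

- Sunday's: doubling the transfer coefficient of the gas phase, all else as stated
- Tuesday's: doubling the saturation concentration of gas phase, all else as stated
- Saturday's: doubling the amount of free catalyst, all else as stated

- the numbers in the tables scatter with a standard deviation of 0.5 percentage points
- at the start none of the gas phase is in solution

Impurity is charged below free catalyst in each recipe, even in teal at 2.6 mM. If each impurity takes one free catalyst, impurity is the limiting reagent of that loss, and the balance leaves in the flask 3.70 mM of working catalyst, c(free catalyst) minus c(impurity).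

I read the last rows as odds: target over the other substrate lost. Violet has 0.160 at 3.20 mM working catalyst, teal 0.156 at 2.30 mM, and amber 0.224 at 3.70 mM. Amber stands highest, but teal reads level with violet, which I lay to scatter. So I pool the three rows into 0.0584 /mM of odds per unit of working catalyst.

Violet loses substrate at 0.0681 /min and amber at 0.0604 /min, though amber holds twice the substrate. So I take the gas as near saturation and count Sunday's as below 2 percentage points.

The second route then runs at 0.0574 /min, and the flask has odds of 0.216. My reckoning gives 8.93%. Saturday's gives 19.3%. Tuesday's, with both routes doubled, gives 13.4%. So I choose Saturday's.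

The forecast parts from me on the choice: it gives 8.4% for the flask and 14.5% after Saturday's, and it names Tuesday's as best, “if first order in gas”.

The flask gives 8.24%, and Saturday's is best, reaching 17.7%.

    gas phase ⇌ dissolved gas, rate k1*(csat - [dissolved gas]) (kL = 7.90 /min)
    substrate + dissolved gas + free catalyst → free catalyst + target (k = 1300 /M²/min)
    substrate + dissolved gas → uncatalysed product (k = 24.0 /M/min)
    free catalyst + impurity → spent catalyst (k = 1600 /M/min)

Saturday's gains 9.5 points against 4.3 points for Tuesday's. Working catalyst is 75.5% of the charge, and free catalyst stands at 75.5% of its charge at 10.0 min. For a neighbour flask charged with 1.2 mM of free catalyst the balance gives 0 mM of working catalyst, yet at 10.0 min that flask still holds 4.95% of its free catalyst and shows 0.466% target.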